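Late in Monday's run the flask looks still: idle adduct A, the resting state, reads 96 %, 97 % and 97 % at 40.0 s, 60.0 s and 90.0 s. The flask you are asked about is that same run followed further: 0.10 M starting complex fed over 30 s into 3.00 equiv incoming ligand, 2.00 equiv leaving ligand and 5.00 mM protic impurity.

Monday's run (percent of the starting complex charged)

| time / s | complex with two exchanged / % | idle adduct A / % | starting complex / % |
|---|---|---|---|
| 10.0 | 0 | 35 | 0 |
| 12.0 | 0 | 39 | 0 |
| 20.0 | 0 | 66 | 0 |
| 25.0 | 0 | 81 | 4 |
| 40.0 | 0 | 96 | 0 |
| 60.0 | 0 | 97 | 3 |
| 90.0 | 2 | 97 | 4 |

(scatter of a reading: 2 percentage points)

- concentration of complex with two exchanged (only what is free in solution) at 4.0 min, in M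
- concentration of idle adduct A at 4.0 min, in M

Here is my own reckoning. Each captured starting complex takes up one leaving ligand, so c(incoming ligand)/c(leaving ligand), the ligand ratio, comes to 2.91. Take the symmetric case as your zero: with both ligands held equally, each exchange multiplies the complex by that ratio, so on this scale c(complex with two exchanged)/c(starting complex) is its square, 8.47. Monday's last readings give 0.500, far below that. With Monday's readings of adduct A flat, I expect the ratio to hold until 4.0 min.

The weak link is the 2 % of complex with two exchanged at 90.0 s, read with a scatter of 2 percentage points. Averaging the last two readings of complex with two exchanged, all its forms counted, gives 0.00100 M, and I commit to that, with 0.0970 M of adduct A.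

The forecast says 0.002 M and 0.09 M, holding that “real conversion is slow”. The flask gives 0.00119 M and 0.0952 M.

    starting complex + incoming ligand ⇌ leaving ligand + complex with one exchanged (K = 0.320, k = 0.200 M⁻¹ s⁻¹)
    complex with one exchanged + incoming ligand ⇌ leaving ligand + complex with two exchanged (K = 0.300, k = 0.0700 M⁻¹ s⁻¹)
    leaving ligand + starting complex ⇌ idle adduct A, settled at all times (K = 520 M⁻¹)
    starting complex + complex with two exchanged ⇌ idle adduct B, settled at all times (K = 7.10 M⁻¹)
    protic impurity + starting complex → quenched substrate (k = 0.270 M⁻¹ s⁻¹)

In this flask the forward half-life of complex with one exchanged passing on to complex with two exchanged, 0.55 min with concentrations as charged, is shorter than the 4.0 min asked, and 85 % of that step's turnover up to the asked time is behind it at 2.00 min, while at 4.0 min the ligand ratio of 2.72 goes with a product-to-starting-complex ratio of 0.0960 of its square. In the neighbour with 12.0 equiv incoming ligand the ligand ratio at 4.00 min is 8.71, and that same fraction of its square, on 1.22 % starting complex, gives 8.89 %, where that flask holds 8.94 % of complex with two exchanged, all its forms counted.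

The earlier runs and the new flask are calculated with constants of no real substance; noise was put on by code.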